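**Retrosynthetic overview**
1. Target ⇐ C9–O desilylation ⇐ ring-closing metathesis at C4=C5, which closes ring B (the ten-membered carbocycle) last ⇐ C8 angelate ester.
2. Ring A (furanone) and the C10 quaternary centre ⇐ gold-catalysed O-cyclisation/1,2-methyl shift (C14 moves from C1 to C10) of an acyclic 2-silyloxy-2-alkynyl ketone. This is the key step.
3. C8–C9 ⇐ boron syn-aldol of an α-silyloxy ketone (C9, C10, C1–C4, C14, C15) with a lactone aldehyde (C5–C8, C11–C13).
4. Ring C (lactone, formed first) ⇐ copper–bis(oxazoline) Mukaiyama aldol (C7–C11) of methyl 3-chloropyruvate with a ketene thioacetal built from S-ethyl thioacetate and acrolein (C6–C7).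
5. Ketone ⇐ butane-2,3-dione + 2-methylbut-1-en-3-yne (C1–C2), then Rubottom oxidation (C9–O). Rings form in the order C, A, B.

Atom labels (germacranolide numbering):
- C1: ketone
- C2=C3: furanone alkene
- C4=C5: ring alkene, with C15 the methyl on C4
- C6: lactone carbinol
- C7: ring-fusion CH
- C8: angelate carbinol
- C9: free carbinol
- C10: quaternary O-carbon, with C14 its methyl
- C11: tertiary carbinol
- C12: lactone C=O
- C13: CH2Cl

Assumption: methyl 3-chloro-2-oxopropanoate is taken as a catalogue compound (otherwise it is one esterification from 3-chloropyruvic acid).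

**Step 1**
Reactants: 1 S-ethyl ethanethioate
Product: 3 1-(ethylsulfanyl)-1-(trimethylsilyloxy)ethene, via lithium thioester enolate 2 (not isolated)
Conditions: LiN(iPr)2, THF, −78 °C; TMSCl
Reagents that add atoms: chlorotrimethylsilane C[Si](C)(C)Cl
Why: Kinetic deprotonation of a thioacetate followed by O-silylation (silyl ketene thioacetal formation) is standard and creates no stereocentre.

**Step 2**
Reactants: 3 1-(ethylsulfanyl)-1-(trimethylsilyloxy)ethene; 4 prop-2-enal (acrolein)
Product: 5 S-ethyl (3R)-3-(trimethylsilyloxy)pent-4-enethioate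
Conditions: TiCl2(OiPr)2/(R)-BINOL (5 mol %), 4 Å MS, toluene, 0 °C
Reagents that add atoms: none
Why: In this catalytic enantioselective Mukaiyama acetate aldol the BINOL–titanium Lewis acid binds the aldehyde oxygen of 4 and exposes one face to 3, which sets C6 (3R in 5, the 6S centre of the target), gives only 1,2-addition and passes the TMS group to the new oxygen.

**Step 3**
Reactants: 5 S-ethyl (3R)-3-(trimethylsilyloxy)pent-4-enethioate
Product: 7 (1Z,3S)-1-(ethylsulfanyl)-1,3-bis(trimethylsilyloxy)penta-1,4-diene, via lithium thioester enolate 6 (not isolated)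
Conditions: LiN(iPr)2, THF, −78 °C; TMSCl
Reagents that add atoms: chlorotrimethylsilane C[Si](C)(C)Cl
Why: Kinetic thioester enolisation in THF with O-silylation (Ireland-type conditions) gives the (Z)-ketene thioacetal faster than β-silyloxide is lost at −78 °C, and C6 is untouched (its descriptor changes only through ligand priorities).

**Step 4**
Reactants: 7 (1Z,3S)-1-(ethylsulfanyl)-1,3-bis(trimethylsilyloxy)penta-1,4-diene; 8 methyl 3-chloro-2-oxopropanoate
Product: 10 S-ethyl (2S,3R,4R)-4-(chloromethyl)-2-ethenyl-4-hydroxy-5-oxooxolane-3-carbothioate, via bis-silylated open-chain aldol adduct 9 (not isolated)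
Conditions: Cu(OTf)2/(R,R)-t-Bu-box (10 mol %), CH2Cl2, −78 → −40 °C; then 1 M HCl, THF, 23 °C
Reagents that add atoms: none
Why: In this copper–bis(oxazoline) Mukaiyama aldol to a chelated α-keto ester, followed by acid desilylation and lactonisation, the square-planar divalent copper chelate of 8 exposes the ketone face that gives 11R, the open transition state gives the 7,11-syn adduct usual for substituted ketene thioacetals, attack anti to the allylic C6–O bond in the H-eclipsed conformer of 7 gives the 6,7-anti relation, the three preferences converge on one isomer, and the freed C6 hydroxyl closes ring C on the methyl ester.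

**Step 5**
Reactants: 10 S-ethyl (2S,3R,4R)-4-(chloromethyl)-2-ethenyl-4-hydroxy-5-oxooxolane-3-carbothioate
Product: 11 (2S,3R,4R)-4-(chloromethyl)-2-ethenyl-4-hydroxy-5-oxooxolane-3-carbaldehyde
Conditions: Et3SiH, Pd/C (5 mol %), acetone, 23 °C, short contact; used at once
Reagents that add atoms: none
Why: In the Fukuyama reduction zerovalent palladium inserts into the C–S bond and the silane delivers hydride under neutral conditions, so the reaction stops at the aldehyde, the sulfur-poisoned surface spares the vinyl group and the allylic C–O bond, and the lactone, the chlorohydrin and the epimerisable C7 centre survive.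

**Step 6**
Reactants: 12 2-methylbut-1-en-3-yne; 13 butane-2,3-dione
Product: 15 (3R)-3-hydroxy-3,6-dimethylhept-6-en-4-yn-2-one, via alkynyl(methyl)zinc 14 (not isolated)
Conditions: 12, Me2Zn, 8-aminomenthol-derived perhydro-1,3-benzoxazine amino alcohol ligand (20 mol %), toluene, 23 °C; 13 (3 equiv), −20 °C; 1 M HCl quench
Reagents that add atoms: none
Why: In this ligand-accelerated 1,2-addition of an alkynylzinc to an α-dicarbonyl compound (the type established for α-keto esters and 1,2-diketones) the chelated diketone is attacked on its Re face to set C1 as R, excess 13 suppresses double addition, and any minor enantiomer is removed later as a diastereomer of 20.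

**Step 7**
Reactants: 15 (3R)-3-hydroxy-3,6-dimethylhept-6-en-4-yn-2-one
Product: 16 (3R)-3,6-dimethyl-2,3-bis(triethylsilyloxy)hepta-1,6-dien-4-yne
Conditions: TESOTf (2.4 equiv), Et3N, CH2Cl2, 0 °C
Reagents that add atoms: triethylsilyl trifluoromethanesulfonate CC[Si](CC)(CC)OS(=O)(=O)C(F)(F)F
Why: In this silyl triflate/amine soft enolisation the ketone has only one enolisable position (the future C9), so a single enol silane forms while the tertiary carbinol is silylated in the same operation and C1 is untouched.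

**Step 8**
Reactants: 16 (3R)-3,6-dimethyl-2,3-bis(triethylsilyloxy)hepta-1,6-dien-4-yne
Product: 18 (3R)-3,6-dimethyl-1,3-bis(triethylsilyloxy)hept-6-en-4-yn-2-one, via silyloxy epoxide 17 (not isolated)
Conditions: mCPBA (1.0 equiv), CH2Cl2, −20 → 0 °C
Reagents that add atoms: 3-chloroperoxybenzoic acid OOC(=O)c1cccc(Cl)c1
Why: In the Rubottom oxidation the electron-rich enol silane is epoxidised far faster than the conjugated isopropenyl group, and the silyloxy epoxide opens with 1,4-silyl migration to the α-silyloxy ketone, which installs the C9 oxygen without creating a stereocentre.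

**Step 9**
Reactants: 18 (3R)-3,6-dimethyl-1,3-bis(triethylsilyloxy)hept-6-en-4-yn-2-one; 11 (2S,3R,4R)-4-(chloromethyl)-2-ethenyl-4-hydroxy-5-oxooxolane-3-carbaldehyde
Product: 20 (3R,4R,5S)-3-(chloromethyl)-5-ethenyl-3-hydroxy-4-[(1S,2R,4R)-1-hydroxy-4,7-dimethyl-3-oxo-2,4-bis(triethylsilyloxy)oct-7-en-5-yn-1-yl]oxolan-2-one, via (Z)-dibutylboron enolate 19 (not isolated)
Conditions: 18 (1.3 equiv), Bu2BOTf, iPr2NEt, CH2Cl2, −78 → 0 °C; 11, −78 °C; then pH 7 buffer, MeOH, H2O2, 0 °C
Reagents that add atoms: none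
Why: In this boron-mediated syn-aldol through a Zimmerman–Traxler chair the bulky quaternary C1 forces the (Z)-enolate and hence the 8,9-syn relation, the enolate reacts on the face that carries the slim alkynyl group when the C1–OSi dipole opposes the enolate C–O bond (α′-silyloxy ketone control), which sets 9R and therefore 8S, this is also the Felkin face of 11 with quaternary C11 as the large group, and the tertiary hydroxyl of 11 is only transiently borylated.

**Step 10**
Reactants: 20 (the aldol adduct of step 9)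
Product: 21 (3R,4R,5S)-3-(chloromethyl)-5-ethenyl-3-hydroxy-4-{(1S,2R)-1-hydroxy-2-[(2R)-2-methyl-3-oxo-5-(prop-1-en-2-yl)-2,3-dihydrofuran-2-yl]-2-(triethylsilyloxy)ethyl}oxolan-2-one
Conditions: AuCl3 (5 mol %), i-PrOH (1.5 equiv), CH2Cl2, 23 °C
Reagents that add atoms: none
Why: Proposed new method: carbophilic trivalent gold activates the enyne triple bond, the C10 ketone oxygen closes 5-endo-dig onto C3, and the resulting 3-silyloxy-3H-furanium ion collapses by a suprafacial 1,2-shift of the C14 methyl group from C1 to C10 (α-ketol/semipinacol type) while i-PrOH takes up the triethylsilyl cation and supplies the proton for protodeauration, so ring A is formed and the C1 configuration from step 6 is copied point-to-point into the quaternary centre (10R); the closest known reactions are the AuCl3- or PtCl2-catalysed cyclisation/1,2-alkyl shift of simple 2-hydroxy-2-alkynyl ketones and the N-iodosuccinimide-triggered version of their silyl ethers, neither of which has been shown as a proton-terminated gold catalysis on a silyl ether, on a ketone flanked by an α′-silyloxy/β′-hydroxy stereodiad, or as a stereochemical relay.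

**Step 11**
Reactants: 21 (the furanone of step 10); 22 (2Z)-2-methylbut-2-enoic acid (angelic acid)
Product: 24 (1S,2R)-1-[(2S,3S,4R)-4-(chloromethyl)-2-ethenyl-4-hydroxy-5-oxooxolan-3-yl]-2-[(2R)-2-methyl-3-oxo-5-(prop-1-en-2-yl)-2,3-dihydrofuran-2-yl]-2-(triethylsilyloxy)ethyl (2Z)-2-methylbut-2-enoate, via mixed angelic trichlorobenzoic anhydride 23 (not isolated)
Conditions: 22, 2,4,6-trichlorobenzoyl chloride, Et3N, toluene, 23 °C; then 21, DMAP (20 mol %), 40 °C
Reagents that add atoms: none
Why: In this Yamaguchi-type mixed-anhydride esterification only the secondary C8 hydroxyl is acylated (C11–OH is tertiary, C9–O is silylated), pre-forming the anhydride and limiting DMAP keeps the Z geometry of the angelate, and because C9–H is no longer acidic after step 10 no β-elimination can occur.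

**Step 12**
Reactants: 24 (the angelate diene of step 11)
Product: 25 (4Z,6S,7S,8S,9R,10R,11R)-13-chloro-11-hydroxy-1-oxo-9-(triethylsilyloxy)-3,10-epoxygermacra-2,4-dien-6,12-olid-8-yl (2Z)-2-methylbut-2-enoate
Conditions: second-generation Hoveyda–Grubbs catalyst (15 mol %), 1,4-benzoquinone (30 mol %), toluene (0.5 mM), 100 °C
Reagents that add atoms: none
Why: In the ring-closing metathesis the catalyst loads on the monosubstituted C5 vinyl group and closes on the isopropenyl group with loss of ethene, the electron-poor trisubstituted angelate and furanone alkenes are inert, and the oxygen-bridged bicyclic frame accommodates only the 4Z trisubstituted alkene.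

**Step 13**
Reactants: 25 (the macrocyclic silyl ether of step 12)
Product: 26 (4Z,6S,7S,8S,9R,10R,11R)-13-chloro-9,11-dihydroxy-1-oxo-3,10-epoxygermacra-2,4-dien-6,12-olid-8-yl (2Z)-2-methylbut-2-enoate (CNP0272644.1)
Conditions: 1 M HCl, THF, 0 → 23 °C
Reagents that add atoms: none
Why: Acidic cleavage of the secondary TES ether is fast under conditions that leave both esters and the furanone intact, it avoids base-promoted 8→9 acyl migration, and the chloride-containing acid would reopen at C13 any 11,13-epoxide formed adventitiously in the earlier amine-containing steps.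

**Compound list**
1 | S-ethyl ethanethioate | CCSC(C)=O | starting material
2 | lithium 1-(ethylsulfanyl)ethen-1-olate | [Li]OC(=C)SCC | intermediate
3 | 1-(ethylsulfanyl)-1-(trimethylsilyloxy)ethene | C=C(SCC)O[Si](C)(C)C | intermediate
4 | prop-2-enal (acrolein) | C=CC=O | starting material
5 | S-ethyl (3R)-3-(trimethylsilyloxy)pent-4-enethioate | CCSC(=O)C[C@H](C=C)O[Si](C)(C)C | intermediate
6 | lithium (1Z,3S)-1-(ethylsulfanyl)-3-(trimethylsilyloxy)penta-1,4-dien-1-olate | CCS/C(O[Li])=C\[C@H](C=C)O[Si](C)(C)C | intermediate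
7 | (1Z,3S)-1-(ethylsulfanyl)-1,3-bis(trimethylsilyloxy)penta-1,4-diene | CCS/C(O[Si](C)(C)C)=C\[C@H](C=C)O[Si](C)(C)C | intermediate
8 | methyl 3-chloro-2-oxopropanoate | COC(=O)C(=O)CCl | starting material
9 | methyl (2R,3R,4S)-2-(chloromethyl)-3-[(ethylsulfanyl)carbonyl]-2,4-bis(trimethylsilyloxy)hex-5-enoate | COC(=O)[C@](CCl)(O[Si](C)(C)C)[C@H](C(=O)SCC)[C@@H](O[Si](C)(C)C)C=C | intermediate
10 | S-ethyl (2S,3R,4R)-4-(chloromethyl)-2-ethenyl-4-hydroxy-5-oxooxolane-3-carbothioate | CCSC(=O)[C@@H]1[C@H](C=C)OC(=O)[C@@]1(O)CCl | intermediate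
11 | (2S,3R,4R)-4-(chloromethyl)-2-ethenyl-4-hydroxy-5-oxooxolane-3-carbaldehyde | O=C[C@@H]1[C@H](C=C)OC(=O)[C@@]1(O)CCl | intermediate
12 | 2-methylbut-1-en-3-yne | C=C(C)C#C | starting material
13 | butane-2,3-dione | CC(=O)C(C)=O | starting material
14 | methyl(3-methylbut-3-en-1-yn-1-yl)zinc | C[Zn]C#CC(C)=C | intermediate
15 | (3R)-3-hydroxy-3,6-dimethylhept-6-en-4-yn-2-one | C=C(C)C#C[C@@](C)(O)C(C)=O | intermediate
16 | (3R)-3,6-dimethyl-2,3-bis(triethylsilyloxy)hepta-1,6-dien-4-yne | C=C(C)C#C[C@@](C)(O[Si](CC)(CC)CC)C(=C)O[Si](CC)(CC)CC | intermediate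
17 | 2-[(2R)-5-methyl-2-(triethylsilyloxy)hex-5-en-3-yn-2-yl]-2-(triethylsilyloxy)oxirane (both epimers at the oxirane carbon) | C=C(C)C#C[C@@](C)(O[Si](CC)(CC)CC)C1(CO1)O[Si](CC)(CC)CC | intermediate
18 | (3R)-3,6-dimethyl-1,3-bis(triethylsilyloxy)hept-6-en-4-yn-2-one | C=C(C)C#C[C@@](C)(O[Si](CC)(CC)CC)C(=O)CO[Si](CC)(CC)CC | intermediate
19 | dibutyl{[(1Z,3R)-3,6-dimethyl-1,3-bis(triethylsilyloxy)hepta-1,6-dien-4-yn-2-yl]oxy}borane | C=C(C)C#C[C@@](C)(O[Si](CC)(CC)CC)/C(OB(CCCC)CCCC)=C/O[Si](CC)(CC)CC | intermediate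
20 | (3R,4R,5S)-3-(chloromethyl)-5-ethenyl-3-hydroxy-4-[(1S,2R,4R)-1-hydroxy-4,7-dimethyl-3-oxo-2,4-bis(triethylsilyloxy)oct-7-en-5-yn-1-yl]oxolan-2-one | C=C(C)C#C[C@@](C)(O[Si](CC)(CC)CC)C(=O)[C@H](O[Si](CC)(CC)CC)[C@@H](O)[C@@H]1[C@H](C=C)OC(=O)[C@@]1(O)CCl | intermediate
21 | (3R,4R,5S)-3-(chloromethyl)-5-ethenyl-3-hydroxy-4-{(1S,2R)-1-hydroxy-2-[(2R)-2-methyl-3-oxo-5-(prop-1-en-2-yl)-2,3-dihydrofuran-2-yl]-2-(triethylsilyloxy)ethyl}oxolan-2-one | C=C(C)C1=CC(=O)[C@](C)(O1)[C@H](O[Si](CC)(CC)CC)[C@@H](O)[C@@H]2[C@H](C=C)OC(=O)[C@@]2(O)CCl | intermediate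
22 | (2Z)-2-methylbut-2-enoic acid (angelic acid) | C/C=C(/C)C(=O)O | starting material
23 | (2Z)-2-methylbut-2-enoic 2,4,6-trichlorobenzoic anhydride | C/C=C(/C)C(=O)OC(=O)c1c(Cl)cc(Cl)cc1Cl | intermediate
24 | (1S,2R)-1-[(2S,3S,4R)-4-(chloromethyl)-2-ethenyl-4-hydroxy-5-oxooxolan-3-yl]-2-[(2R)-2-methyl-3-oxo-5-(prop-1-en-2-yl)-2,3-dihydrofuran-2-yl]-2-(triethylsilyloxy)ethyl (2Z)-2-methylbut-2-enoate | C=C(C)C1=CC(=O)[C@](C)(O1)[C@H](O[Si](CC)(CC)CC)[C@@H](OC(=O)/C(C)=C\C)[C@@H]2[C@H](C=C)OC(=O)[C@@]2(O)CCl | intermediate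
25 | (4Z,6S,7S,8S,9R,10R,11R)-13-chloro-11-hydroxy-1-oxo-9-(triethylsilyloxy)-3,10-epoxygermacra-2,4-dien-6,12-olid-8-yl (2Z)-2-methylbut-2-enoate | C/C=C(/C)C(=O)O[C@H]1[C@@H]2[C@H](/C=C(/C)C3=CC(=O)[C@](C)(O3)[C@@H]1O[Si](CC)(CC)CC)OC(=O)[C@@]2(O)CCl | intermediate
26 | (4Z,6S,7S,8S,9R,10R,11R)-13-chloro-9,11-dihydroxy-1-oxo-3,10-epoxygermacra-2,4-dien-6,12-olid-8-yl (2Z)-2-methylbut-2-enoate (CNP0272644.1) | C/C=C(/C)C(=O)O[C@H]1[C@@H]2[C@H](/C=C(/C)C3=CC(=O)[C@](C)(O3)[C@@H]1O)OC(=O)[C@@]2(O)CCl | target

**Step count**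
- Total steps: 13.
- Longest linear sequence: 10 (steps 1–5, then 9–13). The ketone branch (steps 6–8) is 3 steps.

**The three steps most likely to fail**

*Step 4.* The ketene thioacetal 7 is α-branched and hindered, it can lose β-silyloxide, and a halopyruvate is an untested acceptor.
- The fallback reverses the order in which C7 receives its two substituents. It sets out from 3, 8 and 4.
- The same copper catalyst adds the unsubstituted ketene thioacetal 3 to 8, the best-behaved case of this aldol. This gives methyl (2R)-2-(chloromethyl)-4-(ethylsulfanyl)-4-oxo-2-(trimethylsilyloxy)butanoate F1.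
- Enolisation with c-Hex2BCl/Et3N (E-enolate of a thioester) and an anti-selective boron aldol with acrolein 4 follow. They give methyl (2R,3R,4S)-2-(chloromethyl)-3-[(ethylsulfanyl)carbonyl]-4-hydroxy-2-(trimethylsilyloxy)hex-5-enoate F2, which is separated from its diastereomers.
- 1 M HCl in THF removes the TMS group and lactonises. The fallback comes back to the route at 10.

*Step 10 (the proposed new step).* Three things can go wrong:
- A 1,2-hydride shift from C9, pushed by the C9 silyloxy group, can compete with the methyl shift.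
- Early loss of the C9 TES group would open a 6-endo O-cyclisation.
- AuCl3 may be reduced by the alkenes.

The fallback uses known chemistry. It sets out from 20.
- N-iodosuccinimide (CH2Cl2, 23 °C, dark) triggers the documented iodonium-induced cyclisation/1,2-shift of 2-alkynyl-2-silyloxy ketones. This gives (3R,4R,5S)-3-(chloromethyl)-5-ethenyl-3-hydroxy-4-{(1S,2R)-1-hydroxy-2-[(2R)-4-iodo-2-methyl-3-oxo-5-(prop-1-en-2-yl)-2,3-dihydrofuran-2-yl]-2-(triethylsilyloxy)ethyl}oxolan-2-one F3.
- Reductive removal of the α-iodine with Zn dust in AcOH/THF at 0 °C avoids soluble palladium, which could ionise the allylic lactone. The fallback comes back to the route at 21.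

*Step 12.* A strained ten-membered ring with a trisubstituted alkene has to form next to a bulky C8 ester, and oligomerisation may win.
- The fallback changes the order of events. It sets out from 21.
- Metathesis is run on the unacylated carbinol, which is smaller and can fold through an O8–H···O=C1 hydrogen bond. This gives (4Z,6S,7R,8S,9R,10R,11R)-13-chloro-8,11-dihydroxy-1-oxo-9-(triethylsilyloxy)-3,10-epoxygermacra-2,4-dien-6,12-olide F4.
- The C8 hydroxyl of the closed ring is then acylated with the mixed anhydride 23 as in step 11. The fallback comes back to the route at 25.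

**Further compounds**
F1 | step 4 | methyl (2R)-2-(chloromethyl)-4-(ethylsulfanyl)-4-oxo-2-(trimethylsilyloxy)butanoate | COC(=O)[C@](CCl)(O[Si](C)(C)C)CC(=O)SCC
F2 | step 4 | methyl (2R,3R,4S)-2-(chloromethyl)-3-[(ethylsulfanyl)carbonyl]-4-hydroxy-2-(trimethylsilyloxy)hex-5-enoate | COC(=O)[C@](CCl)(O[Si](C)(C)C)[C@H](C(=O)SCC)[C@@H](O)C=C
F3 | step 10 | (3R,4R,5S)-3-(chloromethyl)-5-ethenyl-3-hydroxy-4-{(1S,2R)-1-hydroxy-2-[(2R)-4-iodo-2-methyl-3-oxo-5-(prop-1-en-2-yl)-2,3-dihydrofuran-2-yl]-2-(triethylsilyloxy)ethyl}oxolan-2-one | C=C(C)C1=C(I)C(=O)[C@](C)(O1)[C@H](O[Si](CC)(CC)CC)[C@@H](O)[C@@H]2[C@H](C=C)OC(=O)[C@@]2(O)CCl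
F4 | step 12 | (4Z,6S,7R,8S,9R,10R,11R)-13-chloro-8,11-dihydroxy-1-oxo-9-(triethylsilyloxy)-3,10-epoxygermacra-2,4-dien-6,12-olide | O[C@H]1[C@@H]2[C@H](/C=C(/C)C3=CC(=O)[C@](C)(O3)[C@@H]1O[Si](CC)(CC)CC)OC(=O)[C@@]2(O)CCl
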